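**Retrosynthetic overview** (locants are azulene locants of the target: C-3 isopropyl carbinol, C-3a/C-8a ring fusion, C-4 ester carbon, C-6 methyl carbinol, C-7=C-8 alkene)

1. The aryl ester at C-4 is made last, by selective acylation of the only secondary hydroxyl of a triol.
2. Key disconnection: in the seven-membered ring the triad C-6(OH)(CH3)–C-7H=C-8H, flanked by the quaternary fusion carbon C-8a, is the water adduct of a cycloheptenyl allyl cation whose central carbon C-7 is a one-carbon insert. Removing C-7 leaves a trans-hydrindene with a C(CH3)=CH double bond. Forward, dibromocarbene closes a cyclopropane on that alkene (forming the C-6–C-7 bond), and strain-driven, silver-promoted opening of the cyclopropane enlarges the six-membered ring to the seven-membered ring and delivers the C-6 hydroxyl.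
3. The cyclohexene of the hydrindene is closed by ring-closing metathesis between a vinyl group on the quaternary carbon and a methallyl carbinol side chain.
4. The cyclopentane with its three contiguous stereocentres comes from 3-methylcyclopent-2-enone: catalytic enantioselective conjugate addition of a 1-silylvinyl alane, anti-aldol trapping of the enolate, then isopropyl addition to the ketone.
5. Order of ring formation: cyclopentane (present from the start) → cyclohexene (metathesis) → cyclopropane ([2+1]) → cycloheptene (electrocyclic ring opening).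

Key step: step 7

Remark: in step 2 the enantiomer of the carbene ligand is the one that gives the (S)-configured quaternary carbon drawn in 6 and 7.

**Step 1**
Reactants: 1 3-methylbut-3-en-1-ol
Product: 2 3-methylbut-3-enal
Conditions: Dess–Martin periodinane, NaHCO3, CH2Cl2, 0 °C; the cold solution is used at once
Reagents that add atoms: none
Why: Buffered Dess–Martin oxidation should give the β,γ-unsaturated aldehyde without migration of the double bond into conjugation.

**Step 2**
Reactants: 3 ethynyl(dimethyl)phenylsilane; 4 3-methylcyclopent-2-en-1-one; 2 3-methylbut-3-enal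
Product: 7 (2S,3S)-2-[(1S)-1-hydroxy-3-methylbut-3-en-1-yl]-3-methyl-3-[1-(dimethylphenylsilyl)ethenyl]cyclopentan-1-one, via alkenylalane 5 (not isolated), via aluminium enolate 6 (not isolated)
Conditions: 3, i-Bu2AlH, hexane, 55 °C; then 4, CuCl2·2H2O (5 mol %), chiral sulfonate-bearing N-heterocyclic carbene (from its imidazolinium salt, 6 mol %), THF, −15 °C; then 2, −78 °C; aq. potassium sodium tartrate
Reagents that add atoms: none
Why: Hydroalumination puts aluminium on the silyl-bearing carbon, the copper–carbene-catalysed conjugate addition of this alkenylalane sets the quaternary centre under catalyst control, and the cyclic (E)-aluminium enolate should add to the aldehyde through a Zimmerman–Traxler chair on the face opposite the bulky silylvinyl group, giving the anti aldol with the side chain cis to the ring methyl (three-component conjugate addition–aldol).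

**Step 3**
Reactants: 7
Product: 8 (1R,2S,3S)-2-[(1S)-1-hydroxy-3-methylbut-3-en-1-yl]-3-methyl-1-(propan-2-yl)-3-[1-(dimethylphenylsilyl)ethenyl]cyclopentan-1-ol
Conditions: i-PrMgCl, CeCl3, THF, −78 → 0 °C
Reagents that add atoms: isopropylmagnesium chloride CC(C)[Mg]Cl
Why: The organocerium reagent should add to the hindered, enolisable β-hydroxy ketone without retro-aldol and from the face opposite the adjacent side chain, so the new tertiary hydroxyl is cis to that chain (organocerium 1,2-addition).

**Step 4**
Reactants: 8
Product: 9 (1R,2S,3R)-3-ethenyl-2-[(1S)-1-hydroxy-3-methylbut-3-en-1-yl]-3-methyl-1-(propan-2-yl)cyclopentan-1-ol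
Conditions: Bu4NF, THF–DMSO, 80 °C
Reagents that add atoms: none
Why: Fluoride-mediated protodesilylation of the alkenyl(dimethylphenyl)silane, helped by the neighbouring alkoxide, should remove the silyl group once it has served as the steric control element, and no stereocentre is touched.

**Step 5**
Reactants: 9
Product: 10 (3R,3aS,4S,7aR)-6,7a-dimethyl-3-(propan-2-yl)-2,3,3a,4,5,7a-hexahydro-1H-indene-3,4-diol
Conditions: second-generation Grubbs catalyst RuCl2(H2IMes)(PCy3)(=CHPh) (5 mol %), CH2Cl2, 40 °C
Reagents that add atoms: none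
Why: Ring-closing olefin metathesis between the vinyl group on the quaternary carbon and the 1,1-disubstituted alkene should give the trisubstituted cyclohexene with loss of ethene; the two arms are trans on the cyclopentane, so the hydrindene is trans-fused and no stereocentre is created.

**Step 6**
Reactants: 10
Product: 11 (3R,3aS,4S,7aR)-6,7a-dimethyl-3-(propan-2-yl)-3,4-bis(triethylsilyloxy)-2,3,3a,4,5,7a-hexahydro-1H-indene
Conditions: Et3SiOTf, 2,6-lutidine, CH2Cl2, −78 → 20 °C
Reagents that add atoms: triethylsilyl trifluoromethanesulfonate CC[Si](CC)(CC)OS(=O)(=O)C(F)(F)F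
Why: The silyl triflate should mask both the secondary and the hindered tertiary hydroxyl, which would otherwise react with the dihalocarbene of the next step; no stereocentre is affected.

**Step 7**
Reactants: 11
Product: 13 (3R,3aS,4S,6R,8aS)-7-bromo-6,8a-dimethyl-3-(propan-2-yl)-3,4-bis(triethylsilyloxy)-1,2,3,3a,4,5,6,8a-octahydroazulen-6-ol, via dibromocyclopropane 12 (not isolated)
Conditions: PhHgCBr3, benzene, 80 °C; then, same flask, AgClO4, 2,6-lutidine, acetone–H2O (10:1), 25 → 40 °C
Reagents that add atoms: phenyl(tribromomethyl)mercury BrC(Br)(Br)[Hg]c1ccccc1; water O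
Why: Thermal α-elimination of PhHgCBr3 releases dibromocarbene, which adds in a concerted [2+1] step to the electron-rich trisubstituted alkene of 11 (the carbene carbon becomes C-7 of the azulene and one of its two new bonds is the C-6–C-7 bond of the target); silver ion then removes the bromide lying over the six-membered ring while the fusion bond of the bicyclo[4.1.0]heptane opens in a disrotatory two-electron electrocyclic process to the cis 2-bromocycloheptenyl cation, which water traps. The closest known reaction type is the dihalocarbene addition/silver-salt ring enlargement of cycloalkenes to 2-halocycloalk-2-en-1-ols. The three-membered ring is closed by cycloaddition, and the seven-membered ring arises not from a further bond formation but from opening of the strained cyclopropane (about 27 kcal/mol), which together with AgBr formation drives the step. The two cyclopropane stereocentres are erased again; the one lasting new stereocentre, the tertiary carbinol C-6, should be set by attack of water on the planar allyl cation from the face opposite the pseudoaxial angular methyl on C-8a, which places the hydroxyl cis to the C-4 silyloxy group. The step needs capture at the methyl-bearing terminus and not at the other terminus or proton loss to a diene: the tertiary terminus carries more positive charge, the secondary terminus is neopentylic (next to quaternary C-8a), the lutidine buffer and the deactivating vinylic bromine keep the tertiary allylic alcohol from re-ionising, and the silyl ethers exclude carbene O–H insertion and neighbouring-group capture.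

**Step 8**
Reactants: 13
Product: 14 (3R,3aS,4S,6R,8aR)-6,8a-dimethyl-3-(propan-2-yl)-3,4-bis(triethylsilyloxy)-1,2,3,3a,4,5,6,8a-octahydroazulen-6-ol
Conditions: Bu3SnH, AIBN (cat.), benzene, 80 °C
Reagents that add atoms: none
Why: Radical-chain tin hydride reduction should replace the vinylic bromine by hydrogen without touching the tertiary allylic alcohol, and the alkene geometry is fixed by the ring.

**Step 9**
Reactants: 14
Product: 15 (3R,3aS,4S,6R,8aR)-6,8a-dimethyl-3-(propan-2-yl)-1,2,3,3a,4,5,6,8a-octahydroazulene-3,4,6-triol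
Conditions: Bu4NF, THF, 25 → 50 °C
Reagents that add atoms: none
Why: Fluoride should cleave both triethylsilyl ethers under basic, non-ionising conditions that the tertiary allylic alcohol tolerates.

**Step 10**
Reactants: 15; 16 4-(acetyloxy)benzoyl chloride
Product: 18 (3R,3aS,4S,6R,8aR)-3,6-dihydroxy-6,8a-dimethyl-3-(propan-2-yl)-1,2,3,3a,4,5,6,8a-octahydroazulen-4-yl 4-hydroxybenzoate, via acetoxybenzoate 17 (not isolated)
Conditions: 16, pyridine, DMAP (cat.), CH2Cl2, 0 → 25 °C; then MeOH, K2CO3 (cat.), 0 °C
Reagents that add atoms: none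
Why: Acyl chloride/DMAP acylation should take only the secondary C-4 hydroxyl (both tertiary hydroxyls are inert) with retention at carbon, and carbonate-catalysed methanolysis then removes the phenolic acetate, which is far more labile than the hindered alkyl benzoate.

**Compound list**

1 | 3-methylbut-3-en-1-ol | CC(=C)CCO | starting material
2 | 3-methylbut-3-enal | CC(=C)CC=O | intermediate
3 | ethynyl(dimethyl)phenylsilane | C#C[Si](C)(C)c1ccccc1 | starting material
4 | 3-methylcyclopent-2-en-1-one | CC1=CC(=O)CC1 | starting material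
5 | [1-(dimethylphenylsilyl)ethenyl]bis(2-methylpropyl)aluminium | C=C([Si](C)(C)c1ccccc1)[Al](CC(C)C)CC(C)C | intermediate
6 | bis(2-methylpropyl)aluminium (3S)-3-methyl-3-[1-(dimethylphenylsilyl)ethenyl]cyclopent-1-en-1-olate | CC(C)C[Al](CC(C)C)OC1=C[C@@](C)(C(=C)[Si](C)(C)c2ccccc2)CC1 | intermediate
7 | (2S,3S)-2-[(1S)-1-hydroxy-3-methylbut-3-en-1-yl]-3-methyl-3-[1-(dimethylphenylsilyl)ethenyl]cyclopentan-1-one | O=C1CC[C@](C)(C(=C)[Si](C)(C)c2ccccc2)[C@H]1[C@@H](O)CC(C)=C | intermediate
8 | (1R,2S,3S)-2-[(1S)-1-hydroxy-3-methylbut-3-en-1-yl]-3-methyl-1-(propan-2-yl)-3-[1-(dimethylphenylsilyl)ethenyl]cyclopentan-1-ol | CC(C)[C@]1(O)CC[C@](C)(C(=C)[Si](C)(C)c2ccccc2)[C@H]1[C@@H](O)CC(C)=C | intermediate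
9 | (1R,2S,3R)-3-ethenyl-2-[(1S)-1-hydroxy-3-methylbut-3-en-1-yl]-3-methyl-1-(propan-2-yl)cyclopentan-1-ol | CC(C)[C@]1(O)CC[C@](C)(C=C)[C@H]1[C@@H](O)CC(C)=C | intermediate
10 | (3R,3aS,4S,7aR)-6,7a-dimethyl-3-(propan-2-yl)-2,3,3a,4,5,7a-hexahydro-1H-indene-3,4-diol | CC(C)[C@]1(O)CC[C@]2(C)C=C(C)C[C@H](O)[C@H]21 | intermediate
11 | (3R,3aS,4S,7aR)-6,7a-dimethyl-3-(propan-2-yl)-3,4-bis(triethylsilyloxy)-2,3,3a,4,5,7a-hexahydro-1H-indene | CC(C)[C@]1(O[Si](CC)(CC)CC)CC[C@]2(C)C=C(C)C[C@H](O[Si](CC)(CC)CC)[C@H]21 | intermediate
12 | dibromocarbene adduct of 11: 7,7-dibromobicyclo[4.1.0]heptane unit fused to the cyclopentane, CBr2 bridge across the former alkene on the face opposite the angular methyl | CC(C)[C@]1(O[Si](CC)(CC)CC)CC[C@]2(C)[C@@H]3C(Br)(Br)[C@]3(C)C[C@H](O[Si](CC)(CC)CC)[C@H]21 | intermediate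
13 | (3R,3aS,4S,6R,8aS)-7-bromo-6,8a-dimethyl-3-(propan-2-yl)-3,4-bis(triethylsilyloxy)-1,2,3,3a,4,5,6,8a-octahydroazulen-6-ol | CC(C)[C@]1(O[Si](CC)(CC)CC)CC[C@]2(C)C=C(Br)[C@](C)(O)C[C@H](O[Si](CC)(CC)CC)[C@H]21 | intermediate
14 | (3R,3aS,4S,6R,8aR)-6,8a-dimethyl-3-(propan-2-yl)-3,4-bis(triethylsilyloxy)-1,2,3,3a,4,5,6,8a-octahydroazulen-6-ol | CC(C)[C@]1(O[Si](CC)(CC)CC)CC[C@]2(C)C=C[C@](C)(O)C[C@H](O[Si](CC)(CC)CC)[C@H]21 | intermediate
15 | (3R,3aS,4S,6R,8aR)-6,8a-dimethyl-3-(propan-2-yl)-1,2,3,3a,4,5,6,8a-octahydroazulene-3,4,6-triol | CC(C)[C@]1(O)CC[C@]2(C)C=C[C@](C)(O)C[C@H](O)[C@H]21 | intermediate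
16 | 4-(acetyloxy)benzoyl chloride | CC(=O)Oc1ccc(cc1)C(Cl)=O | starting material
17 | (3R,3aS,4S,6R,8aR)-3,6-dihydroxy-6,8a-dimethyl-3-(propan-2-yl)-1,2,3,3a,4,5,6,8a-octahydroazulen-4-yl 4-(acetyloxy)benzoate | CC(C)[C@]1(O)CC[C@]2(C)C=C[C@](C)(O)C[C@H](OC(=O)c3ccc(OC(C)=O)cc3)[C@H]21 | intermediate
18 | (3R,3aS,4S,6R,8aR)-3,6-dihydroxy-6,8a-dimethyl-3-(propan-2-yl)-1,2,3,3a,4,5,6,8a-octahydroazulen-4-yl 4-hydroxybenzoate | CC(C)[C@]1(O)CC[C@]2(C)C=C[C@](C)(O)C[C@H](OC(=O)c3ccc(O)cc3)[C@H]21 | target

**Totals**

Total step count: 10. Longest linear sequence: 10 steps (1 → 18; 9 steps counted from enone 4).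

**Steps most likely to fail**

Step 7. The allyl cation may be captured at the wrong terminus or from the wrong face, or may lose a proton to a bromodiene. The fallback forms the same C-6–C-7 bond by carbonyl addition instead of ring enlargement; it sets out from 9 and comes back at 14. Both hydroxyls of 9 are silylated (Et3SiOTf, 2,6-lutidine) to give the bis(triethylsilyl) ether of 9 F1. Ozonolysis of both terminal alkenes (O3, CH2Cl2–MeOH, −78 °C; Me2S) gives the keto aldehyde F2. Stork–Zhao olefination (Ph3P(CH2I)I, NaN(SiMe3)2, THF, −78 °C), in which the aldehyde should react before the methyl ketone, gives the (Z)-iodoalkene F3. An intramolecular Nozaki–Hiyama–Kishi reaction (CrCl2, NiCl2 cat., DMSO–THF) then adds the alkenylchromium to the methyl ketone, closing the seven-membered ring with the tertiary allylic alcohol and giving 14.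

Step 2. Facial or anti/syn selectivity of the aluminium enolate toward the aldehyde may be poor, or the enolate may be sluggish. The fallback separates the two events and uses a boron aldol; it sets out from 4 (with 3) and comes back at 7. The conjugate addition is run as before, but the enolate is trapped with Me3SiOTf to give the isolable trimethylsilyl enol ether F4. MeLi regenerates the regiodefined lithium enolate, n-Bu2BOTf converts it into the boron enolate, and its tighter Zimmerman–Traxler transition state should give the anti aldol 7 with 2 (pH 7 buffer, H2O2 work-up).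

Step 4. Cleavage of the hindered alkenyl–silicon bond may be incomplete. The fallback avoids silicon altogether; it sets out from 4 and comes back at 10. 2-Methylprop-1-enyl(dimethyl)aluminium (from 1-bromo-2-methylprop-1-ene, t-BuLi, Me2AlCl) is added to 4 with copper thiophene-2-carboxylate (C5H3CuO2S) and a chiral phosphoramidite-type ligand, and the enolate is trapped with 2 to give the isobutenyl aldol F5. i-PrMgCl/CeCl3 gives the isobutenyl diol F6. Ring-closing metathesis with the second-generation Grubbs catalyst then expels 2-methylpropene and gives 10 directly.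

**Further compounds**

F1 | step 7 | bis(triethylsilyl) ether of 9: (1R,2S,3R)-3-ethenyl-3-methyl-2-[(1S)-3-methyl-1-(triethylsilyloxy)but-3-en-1-yl]-1-(propan-2-yl)-1-(triethylsilyloxy)cyclopentane | CC(C)[C@]1(O[Si](CC)(CC)CC)CC[C@](C)(C=C)[C@H]1[C@@H](O[Si](CC)(CC)CC)CC(C)=C
F2 | step 7 | keto aldehyde: (1S,2S,3R)-1-methyl-2-[(1S)-3-oxo-1-(triethylsilyloxy)butyl]-3-(propan-2-yl)-3-(triethylsilyloxy)cyclopentane-1-carbaldehyde | CC(C)[C@]1(O[Si](CC)(CC)CC)CC[C@](C)(C=O)[C@H]1[C@@H](O[Si](CC)(CC)CC)CC(C)=O
F3 | step 7 | (Z)-iodoalkene: F2 with the formyl group replaced by a (Z)-2-iodoethenyl group, configuration otherwise unchanged | CC(C)[C@]1(O[Si](CC)(CC)CC)CC[C@](C)(/C=C\I)[C@H]1[C@@H](O[Si](CC)(CC)CC)CC(C)=O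
F4 | step 2 | trimethyl({(3S)-3-methyl-3-[1-(dimethylphenylsilyl)ethenyl]cyclopent-1-en-1-yl}oxy)silane | C[Si](C)(C)OC1=C[C@@](C)(C(=C)[Si](C)(C)c2ccccc2)CC1
F5 | step 4 | (2S,3R)-2-[(1S)-1-hydroxy-3-methylbut-3-en-1-yl]-3-methyl-3-(2-methylprop-1-en-1-yl)cyclopentan-1-one | O=C1CC[C@](C)(C=C(C)C)[C@H]1[C@@H](O)CC(C)=C
F6 | step 4 | (1R,2S,3R)-2-[(1S)-1-hydroxy-3-methylbut-3-en-1-yl]-3-methyl-3-(2-methylprop-1-en-1-yl)-1-(propan-2-yl)cyclopentan-1-ol | CC(C)[C@]1(O)CC[C@](C)(C=C(C)C)[C@H]1[C@@H](O)CC(C)=C
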